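**Retrosynthetic overview**
1. The target comes from its tri-O-benzyl ether by neutral hydrogenolysis as the last step.
2. The flavanone pyranone ring (O1–C2, the only stereocentre) is formed last, by a catalyst-controlled, chalcone-isomerase-type 6-endo oxa-Michael closure of a 2',6'-dihydroxy-4'-methoxychalcone that already carries the finished flavone.
3. That chalcone comes from aldol condensation of a flavone aldehyde with unprotected 2',6'-dihydroxy-4'-methoxyacetophenone.
4. The flavone aldehyde comes from a diaryl ether SNAr between a 5,7-bis(benzyloxy)-4'-fluoroflavone and 4-(benzyloxy)-3-hydroxybenzaldehyde, which differentiates the two halves without a dialdehyde.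
5. The flavone pyranone ring is formed first, by oxidative cyclisation of a 2'-hydroxychalcone (chalcone → flavanone → flavone) made from dibenzyl phloroacetophenone and 4-fluorobenzaldehyde.

Assumption: 4-(benzyloxy)-3-hydroxybenzaldehyde and 2',6'-dihydroxy-4'-methoxyacetophenone are bought as catalogue building blocks; the given SMILES encodes the (2S) flavanone.

**Step 1**
Reactants: 1 2',4',6'-trihydroxyacetophenone
Product: 2 1-[2,4-bis(benzyloxy)-6-hydroxyphenyl]ethan-1-one
Conditions: BnBr (2.1 equiv), K2CO3 (2.2 equiv), DMF, 0 °C → rt, 16 h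
Reagents that add atoms: benzyl bromide BrCc1ccccc1
Why: Williamson ether synthesis in which the 4'-OH and one ortho-OH are alkylated while the last ortho-OH, locked in a hydrogen bond to the acetyl carbonyl, stays free.

**Step 2**
Reactants: 2 1-[2,4-bis(benzyloxy)-6-hydroxyphenyl]ethan-1-one, 3 4-fluorobenzaldehyde
Product: 4 (E)-1-[2,4-bis(benzyloxy)-6-hydroxyphenyl]-3-(4-fluorophenyl)prop-2-en-1-one
Conditions: KOH (50% aq), EtOH–THF, rt, 24 h; then 1 M HCl, 0 °C
Reagents that add atoms: none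
Why: Claisen–Schmidt aldol condensation between the only enolisable ketone and a non-enolisable aldehyde gives the conjugated E-enone by E1cB dehydration, and the aryl fluoride is inert at room temperature.

**Step 3**
Reactants: 4 (E)-1-[2,4-bis(benzyloxy)-6-hydroxyphenyl]-3-(4-fluorophenyl)prop-2-en-1-one
Product: 6 5,7-bis(benzyloxy)-2-(4-fluorophenyl)-4H-chromen-4-one, via racemic 5,7-bis(benzyloxy)-4'-fluoroflavanone 5 (not isolated)
Conditions: I2 (10 mol %), DMSO, 130 °C, 3 h
Reagents that add atoms: none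
Why: I2/DMSO oxidative cyclisation, in which 6-endo oxa-Michael closure to the flavanone is followed by C3 iodination and loss of HI to the flavone while DMSO turns HI back into I2 (the chalcone isomerase then flavone synthase order of events), and benzyl ethers and the C–F bond survive.

**Step 4**
Reactants: 6 5,7-bis(benzyloxy)-2-(4-fluorophenyl)-4H-chromen-4-one, 7 4-(benzyloxy)-3-hydroxybenzaldehyde
Product: 8 4-(benzyloxy)-3-{4-[5,7-bis(benzyloxy)-4-oxo-4H-chromen-2-yl]phenoxy}benzaldehyde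
Conditions: Cs2CO3 (1.5 equiv), DMSO, 120 °C, N2, 12 h
Reagents that add atoms: none
Why: Nucleophilic aromatic substitution (SNAr), because the 4-oxochromen-2-yl group is a para acceptor of about acetyl strength (4'-hydroxyflavone and 4-hydroxyacetophenone have similar acidity), so the phenoxide of 7, the only nucleophile present, displaces fluoride through a Meisenheimer adduct delocalised onto the pyranone carbonyl.

**Step 5**
Reactants: 8 4-(benzyloxy)-3-{4-[5,7-bis(benzyloxy)-4-oxo-4H-chromen-2-yl]phenoxy}benzaldehyde, 9 1-(2,6-dihydroxy-4-methoxyphenyl)ethan-1-one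
Product: 10 (E)-3-(4-(benzyloxy)-3-{4-[5,7-bis(benzyloxy)-4-oxo-4H-chromen-2-yl]phenoxy}phenyl)-1-(2,6-dihydroxy-4-methoxyphenyl)prop-2-en-1-one
Conditions: 9 (1.2 equiv), LiHMDS (3.0 equiv per 9), THF, −78 → 0 °C; then 8, −78 °C → rt, 16 h; 1 M HCl, 0 °C
Reagents that add atoms: none
Why: Claisen–Schmidt condensation run on the preformed trilithium salt of 9 (two phenoxides plus the enolate, no free amide left to attack the aldehyde and no hydroxide to open the flavone), which adds to the aldehyde and loses LiOH to the E-enone; in strong base the open chalcone phenoxide is the stable form, and cold acid releases the 2',6'-dihydroxychalcone before it can cyclise.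

**Step 6**
Reactants: 10 (E)-3-(4-(benzyloxy)-3-{4-[5,7-bis(benzyloxy)-4-oxo-4H-chromen-2-yl]phenoxy}phenyl)-1-(2,6-dihydroxy-4-methoxyphenyl)prop-2-en-1-one
Product: 11 (2S)-2-(4-(benzyloxy)-3-{4-[5,7-bis(benzyloxy)-4-oxo-4H-chromen-2-yl]phenoxy}phenyl)-5-hydroxy-7-methoxy-2,3-dihydro-4H-chromen-4-one
Conditions: quinidine-derived bifunctional thiourea (3,5-bis(trifluoromethyl)phenyl thiourea of 9-amino-9-deoxy-epi-quinidine, 10 mol %), toluene–CH2Cl2 4:1, −20 °C, 24–48 h; filtration through silica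
Reagents that add atoms: none
Why: Proposed new method: the substrate is the 6'-hydroxychalcone type that chalcone isomerase closes, and its ground-state conformer already has one OH chelating the carbonyl (internal acid activation of the enone) and the other, non-chelated and more acidic OH next to Cβ, so the quinuclidine nitrogen acts as general base on that OH while the thiourea binds the carbonyl/phenoxide and shields one enone face for the 6-endo-trig oxa-Michael addition that sets C2 as S (the two OH groups are equivalent, so there is no regiochemical issue, and the uncatalysed closure is negligible in this non-polar medium at −20 °C); the closest known reaction type is the cinchona–thiourea-catalysed intramolecular oxa-Michael cyclisation of 2'-hydroxy enones to flavanones, and the sense of induction is checked by CD (2S: positive band near 330 nm, negative near 290 nm), with the quinine-derived pseudo-enantiomer used instead if the antipode forms.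

**Step 7**
Reactants: 11 (2S)-2-(4-(benzyloxy)-3-{4-[5,7-bis(benzyloxy)-4-oxo-4H-chromen-2-yl]phenoxy}phenyl)-5-hydroxy-7-methoxy-2,3-dihydro-4H-chromen-4-one
Product: 12 (2S)-2-(3-{4-[5,7-dihydroxy-4-oxo-4H-chromen-2-yl]phenoxy}-4-hydroxyphenyl)-5-hydroxy-7-methoxy-2,3-dihydro-4H-chromen-4-one
Conditions: H2 (1 atm), 10% Pd/C, EtOAc–THF 1:1, rt, followed by LC–MS and stopped when the third benzyl group is gone
Reagents that add atoms: none
Why: Hydrogenolysis of the three aryl benzyl ethers under neutral conditions, which neither ring-open nor epimerise the flavanone (C2 stays S), and O-benzyl cleavage is much faster than reduction of the flavone C2=C3 bond or the aryl ketones.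

**Compound list**
1 | 2',4',6'-trihydroxyacetophenone | CC(=O)c1c(O)cc(O)cc1O | starting material
2 | 1-[2,4-bis(benzyloxy)-6-hydroxyphenyl]ethan-1-one | CC(=O)c1c(O)cc(OCc2ccccc2)cc1OCc1ccccc1 | intermediate
3 | 4-fluorobenzaldehyde | O=Cc1ccc(F)cc1 | starting material
4 | (E)-1-[2,4-bis(benzyloxy)-6-hydroxyphenyl]-3-(4-fluorophenyl)prop-2-en-1-one | O=C(/C=C/c1ccc(F)cc1)c1c(O)cc(OCc2ccccc2)cc1OCc1ccccc1 | intermediate
5 | racemic 5,7-bis(benzyloxy)-2-(4-fluorophenyl)-2,3-dihydro-4H-chromen-4-one | O=C1CC(c2ccc(F)cc2)Oc2cc(OCc3ccccc3)cc(OCc3ccccc3)c12 | intermediate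
6 | 5,7-bis(benzyloxy)-2-(4-fluorophenyl)-4H-chromen-4-one | O=c1cc(-c2ccc(F)cc2)oc2cc(OCc3ccccc3)cc(OCc3ccccc3)c12 | intermediate
7 | 4-(benzyloxy)-3-hydroxybenzaldehyde | O=Cc1ccc(OCc2ccccc2)c(O)c1 | starting material
8 | 4-(benzyloxy)-3-{4-[5,7-bis(benzyloxy)-4-oxo-4H-chromen-2-yl]phenoxy}benzaldehyde | O=Cc1ccc(OCc2ccccc2)c(Oc2ccc(-c3cc(=O)c4c(OCc5ccccc5)cc(OCc5ccccc5)cc4o3)cc2)c1 | intermediate
9 | 1-(2,6-dihydroxy-4-methoxyphenyl)ethan-1-one | CC(=O)c1c(O)cc(OC)cc1O | starting material
10 | (E)-3-(4-(benzyloxy)-3-{4-[5,7-bis(benzyloxy)-4-oxo-4H-chromen-2-yl]phenoxy}phenyl)-1-(2,6-dihydroxy-4-methoxyphenyl)prop-2-en-1-one | COc1cc(O)c(C(=O)/C=C/c2ccc(OCc3ccccc3)c(Oc3ccc(-c4cc(=O)c5c(OCc6ccccc6)cc(OCc6ccccc6)cc5o4)cc3)c2)c(O)c1 | intermediate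
11 | (2S)-2-(4-(benzyloxy)-3-{4-[5,7-bis(benzyloxy)-4-oxo-4H-chromen-2-yl]phenoxy}phenyl)-5-hydroxy-7-methoxy-2,3-dihydro-4H-chromen-4-one | COc1cc(O)c2c(c1)O[C@H](c1ccc(OCc3ccccc3)c(Oc3ccc(-c4cc(=O)c5c(OCc6ccccc6)cc(OCc6ccccc6)cc5o4)cc3)c1)CC2=O | intermediate
12 | (2S)-2-(3-{4-[5,7-dihydroxy-4-oxo-4H-chromen-2-yl]phenoxy}-4-hydroxyphenyl)-5-hydroxy-7-methoxy-2,3-dihydro-4H-chromen-4-one | COc1cc(O)c2c(c1)O[C@H](c1ccc(O)c(Oc3ccc(-c4cc(=O)c5c(O)cc(O)cc5o4)cc3)c1)CC2=O | target

**Total step count:** 7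
**Longest linear sequence:** 7 steps (1 → 2 → 4 → 6 → 8 → 10 → 11 → 12)

**Three steps most likely to fail**

Step 6 (enantioselectivity of the direct chalcone closure, or erosion by reversible ring opening). The fallback sets out from 10 and comes back at 11. Chalcone 10 is closed without stereocontrol (NaOAc, EtOH–THF, 60 °C) to the racemic tri-O-benzyl flavanone F1. F1 is resolved by preparative chiral SFC on an amylose carbamate phase into 11 and the (2R)-antipode F2. F2 is reopened to 10 with KOH in EtOH–THF at rt followed by cold acidification, and recycled.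

Step 5 (condensation of the unprotected dihydroxyacetophenone, or premature racemic closure of 10 during isolation). The fallback sets out from 9, uses 8, and comes back at 12. Acetophenone 9 is monobenzylated (BnBr 1.05 equiv, K2CO3, acetone, reflux) to 1-[2-(benzyloxy)-6-hydroxy-4-methoxyphenyl]ethan-1-one F3. A classical Claisen–Schmidt condensation of F3 with 8 (KOH, EtOH–THF, rt) gives the 6'-O-benzyl chalcone F4, which is stable because its only free OH is chelated. The same cinchona thiourea (toluene, rt) closes F4 to the tetra-O-benzyl (2S)-flavanone F5. Hydrogenolysis of F5 (H2, Pd/C, EtOAc–THF) gives 12.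

Step 4 (the fluoroflavone may be too weak an SNAr acceptor, or the pyranone may be attacked at C2). The fallback sets out from 2 and comes back at 8. Ketone 2 is condensed with 4-bromobenzaldehyde F6 (bought) under KOH in EtOH–THF to (E)-1-[2,4-bis(benzyloxy)-6-hydroxyphenyl]-3-(4-bromophenyl)prop-2-en-1-one F7. Oxidative cyclisation of F7 (I2 cat., DMSO, 130 °C) gives 5,7-bis(benzyloxy)-2-(4-bromophenyl)-4H-chromen-4-one F8. A copper-catalysed Ullmann ether coupling of F8 with 7 (CuI, picolinic acid, K3PO4, DMSO, 90 °C) gives 8.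

**Further compounds**
F1 | step 6 | racemic 2-(4-(benzyloxy)-3-{4-[5,7-bis(benzyloxy)-4-oxo-4H-chromen-2-yl]phenoxy}phenyl)-5-hydroxy-7-methoxy-2,3-dihydro-4H-chromen-4-one | COc1cc(O)c2c(c1)OC(c1ccc(OCc3ccccc3)c(Oc3ccc(-c4cc(=O)c5c(OCc6ccccc6)cc(OCc6ccccc6)cc5o4)cc3)c1)CC2=O
F2 | step 6 | (2R)-2-(4-(benzyloxy)-3-{4-[5,7-bis(benzyloxy)-4-oxo-4H-chromen-2-yl]phenoxy}phenyl)-5-hydroxy-7-methoxy-2,3-dihydro-4H-chromen-4-one | COc1cc(O)c2c(c1)O[C@@H](c1ccc(OCc3ccccc3)c(Oc3ccc(-c4cc(=O)c5c(OCc6ccccc6)cc(OCc6ccccc6)cc5o4)cc3)c1)CC2=O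
F3 | step 5 | 1-[2-(benzyloxy)-6-hydroxy-4-methoxyphenyl]ethan-1-one | CC(=O)c1c(O)cc(OC)cc1OCc1ccccc1
F4 | step 5 | (E)-3-(4-(benzyloxy)-3-{4-[5,7-bis(benzyloxy)-4-oxo-4H-chromen-2-yl]phenoxy}phenyl)-1-[2-(benzyloxy)-6-hydroxy-4-methoxyphenyl]prop-2-en-1-one | COc1cc(O)c(C(=O)/C=C/c2ccc(OCc3ccccc3)c(Oc3ccc(-c4cc(=O)c5c(OCc6ccccc6)cc(OCc6ccccc6)cc5o4)cc3)c2)c(OCc2ccccc2)c1
F5 | step 5 | (2S)-5-(benzyloxy)-2-(4-(benzyloxy)-3-{4-[5,7-bis(benzyloxy)-4-oxo-4H-chromen-2-yl]phenoxy}phenyl)-7-methoxy-2,3-dihydro-4H-chromen-4-one | COc1cc(OCc2ccccc2)c2c(c1)O[C@H](c1ccc(OCc3ccccc3)c(Oc3ccc(-c4cc(=O)c5c(OCc6ccccc6)cc(OCc6ccccc6)cc5o4)cc3)c1)CC2=O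
F6 | step 4 | 4-bromobenzaldehyde (bought) | O=Cc1ccc(Br)cc1
F7 | step 4 | (E)-1-[2,4-bis(benzyloxy)-6-hydroxyphenyl]-3-(4-bromophenyl)prop-2-en-1-one | O=C(/C=C/c1ccc(Br)cc1)c1c(O)cc(OCc2ccccc2)cc1OCc1ccccc1
F8 | step 4 | 5,7-bis(benzyloxy)-2-(4-bromophenyl)-4H-chromen-4-one | O=c1cc(-c2ccc(Br)cc2)oc2cc(OCc3ccccc3)cc(OCc3ccccc3)c12
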